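**Retrosynthetic overview**
- Target ⇐ hydrogenolysis of two benzyl ethers on ring B and protonation of a disodium 6,7-disulfate; the sulfates ⇐ bis-sulfation of a 5,6,7-triol in which the 5-OH, hydrogen-bonded to the C4 carbonyl, stays free.
- Flavone core ⇐ one three-component carbonylative Sonogashira annulation (key step): ring A o-iodophenol + CO (becomes C4) + ring B aryl acetylene (C2, C3).
- Rings A and B come preformed from aromatic starting materials; ring C is the only ring made and is formed last.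
- Orthogonality: ring A carries MOM ethers (acid-labile, removed before sulfation); ring B carries benzyl ethers (removed after sulfation).
- Iodophenol ⇐ 3,4,5-trihydroxybenzaldehyde (MOM protection, Dakin-type oxidation, iodination); alkyne ⇐ 3,4-bis(benzyloxy)benzaldehyde (Ohira–Bestmann).

Assumption: the target has no stereocentre, so no asymmetric step is needed; it is made as the free bis(hydrogen sulfate) exactly as drawn, released from its stable disodium salt in the last operation and kept cold.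

**Route**

Step 1
Reactants: 1 3,4,5-trihydroxybenzaldehyde
Product: 2 3,4,5-tris(methoxymethoxy)benzaldehyde
Conditions: MOMCl (4 equiv), K2CO3 (6 equiv), DMF, 0 °C → rt, N2
Reagents that add atoms: chloromethyl methyl ether (MOMCl), COCCl
Why: Williamson-type O-alkylation of the three phenoxides gives the MOM acetals, which are stable to base, amines, peracid and palladium but cleaved later by acid without touching benzyl ethers; no stereocentre is formed.

Step 2
Reactants: 2 3,4,5-tris(methoxymethoxy)benzaldehyde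
Product: 4 3,4,5-tris(methoxymethoxy)phenol, via aryl formate 3 (not isolated)
Conditions: mCPBA (1.3 equiv), CH2Cl2, 0 °C → rt; aq. NaHCO3 wash; then K2CO3 (0.2 equiv), MeOH, rt
Reagents that add atoms: 3-chloroperoxybenzoic acid (mCPBA), O=C(OO)c1cccc(Cl)c1
Why: Baeyer–Villiger (Dakin-type) oxidation, in which the electron-rich trialkoxyaryl group migrates in preference to hydrogen to give formate 3, which base-catalysed methanolysis converts to the phenol; no stereocentre is formed.

Step 3
Reactants: 4 3,4,5-tris(methoxymethoxy)phenol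
Product: 5 2-iodo-3,4,5-tris(methoxymethoxy)phenol
Conditions: NIS (1.0 equiv), MeCN, −20 → 0 °C, dark
Reagents that add atoms: N-iodosuccinimide (NIS), O=C1CCC(=O)N1I
Why: Electrophilic aromatic iodination of an activated phenol whose para position is blocked and whose two ortho positions are equivalent, so one equivalent of NIS at low temperature gives the single mono-iodide; no stereocentre is formed.

Step 4
Reactants: 6 3,4-bis(benzyloxy)benzaldehyde
Product: 7 1,2-bis(benzyloxy)-4-ethynylbenzene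
Conditions: dimethyl (1-diazo-2-oxopropyl)phosphonate (1.3 equiv), K2CO3 (2 equiv), MeOH–THF, 0 °C → rt
Reagents that add atoms: Ohira–Bestmann reagent, dimethyl (1-diazo-2-oxopropyl)phosphonate, CC(=O)C(=[N+]=[N-])P(=O)(OC)OC
Why: Seyferth–Gilbert homologation in the Ohira–Bestmann variant converts the non-enolisable aryl aldehyde into the terminal alkyne in one step under conditions that leave benzyl ethers untouched; no stereocentre is formed.

Step 5
Reactants: 5 2-iodo-3,4,5-tris(methoxymethoxy)phenol; 7 1,2-bis(benzyloxy)-4-ethynylbenzene (1.3 equiv)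
Product: 9 2-[3,4-bis(benzyloxy)phenyl]-5,6,7-tris(methoxymethoxy)-4H-chromen-4-one, via ynone 8 (not isolated)
Conditions: PdCl2(dppf) (5 mol %), CO (20 bar), Et2NH, 120 °C, autoclave
Reagents that add atoms: carbon monoxide, [C-]#[O+]
Why: Carbonylative Sonogashira annulation, in which zerovalent palladium inserts into the C–I bond, CO insertion and alkynyl transfer give o-hydroxyaryl ynone 8, and the secondary amine steers the phenol into 6-endo oxa-Michael closure (flavone, not the 5-exo aurone), forming ring C in one operation; no stereocentre is formed.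

Step 6
Reactants: 9 2-[3,4-bis(benzyloxy)phenyl]-5,6,7-tris(methoxymethoxy)-4H-chromen-4-one
Product: 10 2-[3,4-bis(benzyloxy)phenyl]-5,6,7-trihydroxy-4H-chromen-4-one
Conditions: HCl (1.25 M in MeOH), THF, 45 °C, Ar
Reagents that add atoms: none
Why: Acid-catalysed transacetalisation to methanol removes the three MOM groups while benzyl ethers and the flavone are inert, and the 5,6,7-trihydroxy pattern is the thermodynamically preferred one so no Wessely–Moser scrambling is possible; no stereocentre is formed.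

Step 7
Reactants: 10 2-[3,4-bis(benzyloxy)phenyl]-5,6,7-trihydroxy-4H-chromen-4-one
Product: 12 disodium 2-[3,4-bis(benzyloxy)phenyl]-5-hydroxy-4-oxo-4H-chromene-6,7-diyl bis(sulfate), via bis(pyridinium) disulfate 11 (not isolated)
Conditions: SO3·pyridine (5 equiv), pyridine–DMF, rt → 40 °C; then aq. NaHCO3 to pH 8; C18 reversed-phase chromatography (H2O–MeOH)
Reagents that add atoms: sulfur trioxide–pyridine complex, O=S(=O)([O-])[n+]1ccccc1; sodium hydrogen carbonate, OC(=O)[O-].[Na+]
Why: O-sulfation of phenols with an SO3–amine complex takes the free 7-OH and 6-OH, whereas the 5-OH is held in a strong hydrogen bond to the C4 carbonyl and is the least reactive hydroxyl of a flavone, and ring B is blocked as benzyl ethers; no stereocentre is formed.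

Step 8
Reactants: 12 disodium 2-[3,4-bis(benzyloxy)phenyl]-5-hydroxy-4-oxo-4H-chromene-6,7-diyl bis(sulfate)
Product: 14 6-hydroxyluteolin 6,7-disulfate [2-(3,4-dihydroxyphenyl)-5-hydroxy-4-oxo-4H-chromene-6,7-diyl bis(hydrogen sulfate)], via debenzylated disodium salt 13 (not isolated)
Conditions: H2 (1 atm), 10% Pd/C, MeOH–H2O (4:1), rt; filter; then 1 M HCl (2.0 equiv), 0 °C; cold C18 desalting, lyophilisation
Reagents that add atoms: none
Why: Catalytic hydrogenolysis cleaves the two benzyl ethers while aryl sulfate monoesters and the flavone C2–C3 double bond survive at 1 atm, and two equivalents of strong acid at 0 °C then protonate the sulfate monoanions to the target as drawn; no stereocentre is formed.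

**Compound list**
1 | 3,4,5-trihydroxybenzaldehyde | O=Cc1cc(O)c(O)c(O)c1 | starting material
2 | 3,4,5-tris(methoxymethoxy)benzaldehyde | O=Cc1cc(OCOC)c(OCOC)c(OCOC)c1 | intermediate
3 | 3,4,5-tris(methoxymethoxy)phenyl formate | O=COc1cc(OCOC)c(OCOC)c(OCOC)c1 | intermediate
4 | 3,4,5-tris(methoxymethoxy)phenol | Oc1cc(OCOC)c(OCOC)c(OCOC)c1 | intermediate
5 | 2-iodo-3,4,5-tris(methoxymethoxy)phenol | Oc1cc(OCOC)c(OCOC)c(OCOC)c1I | intermediate
6 | 3,4-bis(benzyloxy)benzaldehyde | O=Cc1ccc(OCc2ccccc2)c(OCc2ccccc2)c1 | starting material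
7 | 1,2-bis(benzyloxy)-4-ethynylbenzene | C#Cc1ccc(OCc2ccccc2)c(OCc2ccccc2)c1 | intermediate
8 | 3-[3,4-bis(benzyloxy)phenyl]-1-[2-hydroxy-4,5,6-tris(methoxymethoxy)phenyl]prop-2-yn-1-one | O=C(C#Cc1ccc(OCc2ccccc2)c(OCc2ccccc2)c1)c1c(O)cc(OCOC)c(OCOC)c1OCOC | intermediate
9 | 2-[3,4-bis(benzyloxy)phenyl]-5,6,7-tris(methoxymethoxy)-4H-chromen-4-one | O=c1cc(-c2ccc(OCc3ccccc3)c(OCc3ccccc3)c2)oc2cc(OCOC)c(OCOC)c(OCOC)c12 | intermediate
10 | 2-[3,4-bis(benzyloxy)phenyl]-5,6,7-trihydroxy-4H-chromen-4-one | O=c1cc(-c2ccc(OCc3ccccc3)c(OCc3ccccc3)c2)oc2cc(O)c(O)c(O)c12 | intermediate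
11 | bis(pyridinium) 2-[3,4-bis(benzyloxy)phenyl]-5-hydroxy-4-oxo-4H-chromene-6,7-diyl bis(sulfate) | O=c1cc(-c2ccc(OCc3ccccc3)c(OCc3ccccc3)c2)oc2cc(OS(=O)(=O)[O-])c(OS(=O)(=O)[O-])c(O)c12.c1cc[nH+]cc1.c1cc[nH+]cc1 | intermediate
12 | disodium 2-[3,4-bis(benzyloxy)phenyl]-5-hydroxy-4-oxo-4H-chromene-6,7-diyl bis(sulfate) | O=c1cc(-c2ccc(OCc3ccccc3)c(OCc3ccccc3)c2)oc2cc(OS(=O)(=O)[O-])c(OS(=O)(=O)[O-])c(O)c12.[Na+].[Na+] | intermediate
13 | disodium 2-(3,4-dihydroxyphenyl)-5-hydroxy-4-oxo-4H-chromene-6,7-diyl bis(sulfate) | O=c1cc(-c2ccc(O)c(O)c2)oc2cc(OS(=O)(=O)[O-])c(OS(=O)(=O)[O-])c(O)c12.[Na+].[Na+] | intermediate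
14 | 6-hydroxyluteolin 6,7-disulfate | O=c1cc(-c2ccc(O)c(O)c2)oc2cc(OS(=O)(=O)O)c(OS(=O)(=O)O)c(O)c12 | target

**Totals**
Total step count: 8. Longest linear sequence: 7 steps (steps 1, 2, 3, 5, 6, 7, 8 from compound 1); step 4 is the one-step side branch to the alkyne.

**Steps most likely to fail, with fallbacks**

Step 5 (carbonylative annulation). The aryl iodide is hindered and electron-rich, and direct alkynylation (leading to a benzofuran) or aminocarbonylation by Et2NH can compete with the desired path. The fallback sets out from phenol 4 (with alkyne 7) and comes back at ynone 8, using neither CO nor the aryl iodide. Phenol 4 is ortho-formylated (MgCl2, Et3N, paraformaldehyde, MeCN, reflux) to 2-hydroxy-4,5,6-tris(methoxymethoxy)benzaldehyde F1. The lithium acetylide of 7 (n-BuLi, THF, −78 °C, 2.2 equiv) adds to it to give racemic 3-[3,4-bis(benzyloxy)phenyl]-1-[2-hydroxy-4,5,6-tris(methoxymethoxy)phenyl]prop-2-yn-1-ol F2. MnO2 in CH2Cl2 oxidises this to ynone 8, which is closed to 9 by warming in Et2NH.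

Step 7 (bis-sulfation). The 6-OH is flanked on both sides and may react sluggishly, excess reagent may touch the 5-OH, and ionic regioisomers are hard to separate. The fallback sets out from triol 10 and comes back at target 14, using protected sulfate diesters that can be purified on silica. Triol 10 is treated with 2,2,2-trichloroethyl chlorosulfate (2.2 equiv), Et3N and DMAP in THF at 0 °C to give 2-[3,4-bis(benzyloxy)phenyl]-5-hydroxy-4-oxo-4H-chromene-6,7-diyl bis(2,2,2-trichloroethyl) bis(sulfate) F3. Pd/C with HCO2NH4 in MeOH then removes both trichloroethyl groups and both benzyl ethers in one pot, giving diammonium 2-(3,4-dihydroxyphenyl)-5-hydroxy-4-oxo-4H-chromene-6,7-diyl bis(sulfate) F4. This is acidified with 1 M HCl (2 equiv) at 0 °C and desalted cold to give 14.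

Step 8 (hydrogenolysis on the dianionic disulfate). Debenzylation may stall or over-reduce the C2–C3 bond. The fallback sets out from flavone 9 and comes back at disodium salt 13, moving the hydrogenolysis ahead of sulfation and using base-labile esters on ring B. It does not remove the other risk of step 8, the lability of the free acid, because it rejoins before the acidification.
- Flavone 9 is hydrogenolysed (H2, Pd/C, EtOAc–MeOH) to 2-(3,4-dihydroxyphenyl)-5,6,7-tris(methoxymethoxy)-4H-chromen-4-one F5.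
- Pivaloyl chloride, Et3N and DMAP in CH2Cl2 give 4-[5,6,7-tris(methoxymethoxy)-4-oxo-4H-chromen-2-yl]-1,2-phenylene bis(2,2-dimethylpropanoate) F6.
- HCl in MeOH–THF at rt to 40 °C removes the MOM groups (the hindered pivalates survive) to give 4-(5,6,7-trihydroxy-4-oxo-4H-chromen-2-yl)-1,2-phenylene bis(2,2-dimethylpropanoate) F7.
- SO3·pyridine in pyridine–DMF gives bis(pyridinium) 2-[3,4-bis(pivaloyloxy)phenyl]-5-hydroxy-4-oxo-4H-chromene-6,7-diyl bis(sulfate) F8, converted by aq. NaHCO3 into disodium 2-[3,4-bis(pivaloyloxy)phenyl]-5-hydroxy-4-oxo-4H-chromene-6,7-diyl bis(sulfate) F9.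
- Ammonolysis of the pivalates (7 M NH3 in MeOH, 0 °C → rt, Ar; sulfate monoesters are inert) and evaporation give 13, which is acidified as in step 8.

**Further compounds**
F1 | step 5 | 2-hydroxy-4,5,6-tris(methoxymethoxy)benzaldehyde | O=Cc1c(O)cc(OCOC)c(OCOC)c1OCOC
F2 | step 5 | racemic 3-[3,4-bis(benzyloxy)phenyl]-1-[2-hydroxy-4,5,6-tris(methoxymethoxy)phenyl]prop-2-yn-1-ol | OC(C#Cc1ccc(OCc2ccccc2)c(OCc2ccccc2)c1)c1c(O)cc(OCOC)c(OCOC)c1OCOC
F3 | step 7 | 2-[3,4-bis(benzyloxy)phenyl]-5-hydroxy-4-oxo-4H-chromene-6,7-diyl bis(2,2,2-trichloroethyl) bis(sulfate) | O=c1cc(-c2ccc(OCc3ccccc3)c(OCc3ccccc3)c2)oc2cc(OS(=O)(=O)OCC(Cl)(Cl)Cl)c(OS(=O)(=O)OCC(Cl)(Cl)Cl)c(O)c12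
F4 | step 7 | diammonium 2-(3,4-dihydroxyphenyl)-5-hydroxy-4-oxo-4H-chromene-6,7-diyl bis(sulfate) | O=c1cc(-c2ccc(O)c(O)c2)oc2cc(OS(=O)(=O)[O-])c(OS(=O)(=O)[O-])c(O)c12.[NH4+].[NH4+]
F5 | step 8 | 2-(3,4-dihydroxyphenyl)-5,6,7-tris(methoxymethoxy)-4H-chromen-4-one | O=c1cc(-c2ccc(O)c(O)c2)oc2cc(OCOC)c(OCOC)c(OCOC)c12
F6 | step 8 | 4-[5,6,7-tris(methoxymethoxy)-4-oxo-4H-chromen-2-yl]-1,2-phenylene bis(2,2-dimethylpropanoate) | O=c1cc(-c2ccc(OC(=O)C(C)(C)C)c(OC(=O)C(C)(C)C)c2)oc2cc(OCOC)c(OCOC)c(OCOC)c12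
F7 | step 8 | 4-(5,6,7-trihydroxy-4-oxo-4H-chromen-2-yl)-1,2-phenylene bis(2,2-dimethylpropanoate) | O=c1cc(-c2ccc(OC(=O)C(C)(C)C)c(OC(=O)C(C)(C)C)c2)oc2cc(O)c(O)c(O)c12
F8 | step 8 | bis(pyridinium) 2-[3,4-bis(pivaloyloxy)phenyl]-5-hydroxy-4-oxo-4H-chromene-6,7-diyl bis(sulfate) | O=c1cc(-c2ccc(OC(=O)C(C)(C)C)c(OC(=O)C(C)(C)C)c2)oc2cc(OS(=O)(=O)[O-])c(OS(=O)(=O)[O-])c(O)c12.c1cc[nH+]cc1.c1cc[nH+]cc1
F9 | step 8 | disodium 2-[3,4-bis(pivaloyloxy)phenyl]-5-hydroxy-4-oxo-4H-chromene-6,7-diyl bis(sulfate) | O=c1cc(-c2ccc(OC(=O)C(C)(C)C)c(OC(=O)C(C)(C)C)c2)oc2cc(OS(=O)(=O)[O-])c(OS(=O)(=O)[O-])c(O)c12.[Na+].[Na+]
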